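The whole plan rests on cutting the acyl chain between C17 and C18 (ester carbonyl = C1). The key step exploits the fact that C2–C36 form an unbranched, unsubstituted saturated chain, remote from the only ring (the para-substituted benzene of tyrosol). Both halves are therefore plain primary alkyl radicals, obtainable by anodic decarboxylation. One mixed Kolbe electrolysis joins the nineteen-carbon radical from arachidic acid to a seventeen-carbon ester-terminated radical. This completes all 36 acyl carbons with the tyrosol ester already in place. The precursor is octadecanedioic acid carrying one free carboxyl group and one 4-acetoxyphenethyl ester. The phenol is acetyl-masked against anodic oxidation and freed last by aminolysis.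

Key step: step 4

Remark: carbon count is 19 C (6 minus CO2) + 16 CH2 + 1 C=O (5 minus CO2) = 36 acyl carbons; the target has no stereocentre and no double-bond geometry; 3 and 1-bromononadecane (fallback only) are taken as purchasable.

Step 1
Reactants: 1 tyrosol
Product: 2 4-(2-hydroxyethyl)phenyl acetate
Conditions: NaOH (1.05 equiv, 1 M aq), Ac2O (1.05 equiv), ice–water, 0 °C, 20 min
Reagents that add atoms: acetic anhydride, CC(=O)OC(C)=O
Why: Schotten–Baumann-type O-acetylation, in which only the phenol (pKa about 10) is ionised and its phenoxide takes up the anhydride far faster than the neutral primary alcohol or water, while the falling pH and the cold, short contact time prevent saponification of 2.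

Step 2
Reactants: 2 4-(2-hydroxyethyl)phenyl acetate; 3 18-(tert-butoxy)-18-oxooctadecanoic acid
Product: 4 1-tert-butyl 18-[2-(4-acetoxyphenyl)ethyl] octadecanedioate
Conditions: EDC·HCl (1.3 equiv), DMAP (0.1 equiv), CH2Cl2, 0 °C to rt
Reagents that add atoms: none
Why: Steglich esterification, in which carbodiimide activation of 3 with DMAP as acyl-transfer catalyst acylates the only free hydroxyl group, the low DMAP loading and cold start keep acetyl transfer from the aryl acetate negligible, and the urea is removed by an aqueous wash.

Step 3
Reactants: 4 1-tert-butyl 18-[2-(4-acetoxyphenyl)ethyl] octadecanedioate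
Product: 5 18-[2-(4-acetoxyphenyl)ethoxy]-18-oxooctadecanoic acid
Conditions: TFA–CH2Cl2 1:3, rt; co-evaporation with toluene
Reagents that add atoms: none
Why: Acidolysis of a tert-butyl ester by alkyl–oxygen fission through the tert-butyl cation, a path closed to the primary phenethyl ester and the aryl acetate, which meet no nucleophile in the anhydrous medium, while the acetoxy-deactivated ring should escape tert-butylation.

Step 4
Reactants: 5 18-[2-(4-acetoxyphenyl)ethoxy]-18-oxooctadecanoic acid; 6 arachidic acid
Product: 9 2-(4-acetoxyphenyl)ethyl hexatriacontanoate, via nonadecyl radical 7 (not isolated), via ester-bearing heptadecyl radical 8 (not isolated)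
Conditions: undivided cell, smooth Pt foil anode, larger Pt gauze cathode, 6 (5 equiv, then 1 equiv late in the run), KOH (5 mol % of total acid, pre-dissolved with 6 before 5 is added), MeOH–cyclohexane 2:1, 50 °C, constant current ca. 0.25 A cm−2, current cut while the electrolyte is still acidic
Reagents that add atoms: none
Why: Both carboxylates adsorb on the platinum anode, give up one electron and CO2, and the primary radicals 7 and 8 combine at the electrode surface to form the C17–C18 σ-bond, while carboxyl protons are reduced to H2 at the cathode. This is the classical mixed Kolbe electrolysis (Brown–Walker variant) of a fatty acid with a dicarboxylic acid half-ester, the established way to lengthen fatty chains. No ring is closed and no stereocentre is created. Cross- over homo-coupling is only statistical and is pushed by the excess of cheap 6, whose dimer octatriacontane is an alkane and thus far less polar than 9, while the dimer of 8 is a tetraester and far more polar. Carboxylate oxidation must also beat arene oxidation, which is secured by the acetoxy group (no free or alkylated phenol oxygen), the sixteen methylenes between ring and carboxylate, and the dense carboxylate layer at high current density, and unbranched primary radicals resist further oxidation to cations. The aryl acetate and the phenethyl ester should survive because the bulk stays buffered on the acidic side: KOH is consumed by 6 beforehand, no pyridine or amine is present, the large cathode and the acid reservoir quench cathodic methoxide, and cyclohexane keeps the waxy products off the anode.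

Step 5
Reactants: 9 2-(4-acetoxyphenyl)ethyl hexatriacontanoate
Product: 10 2-(4-hydroxyphenyl)ethyl hexatriacontanoate
Conditions: pyrrolidine (3 equiv), THF, 40 °C; dilute citric acid wash, recrystallisation from EtOAc
Reagents that add atoms: none
Why: Chemoselective aminolysis, in which the aryl acetate (phenoxide leaving group, pKa about 10) acylates pyrrolidine readily whereas the unactivated primary alkyl ester (alkoxide leaving group, pKa about 16) is inert to amines at this temperature, and warm anhydrous THF keeps the waxy substrate dissolved where aqueous methanol would not.

Compound list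
1 | tyrosol, 2-(4-hydroxyphenyl)ethanol | OCCc1ccc(O)cc1 | starting material
2 | 4-(2-hydroxyethyl)phenyl acetate | CC(=O)Oc1ccc(CCO)cc1 | intermediate
3 | 18-(tert-butoxy)-18-oxooctadecanoic acid | CC(C)(C)OC(=O)CCCCCCCCCCCCCCCCC(=O)O | starting material
4 | 1-tert-butyl 18-[2-(4-acetoxyphenyl)ethyl] octadecanedioate | CC(C)(C)OC(=O)CCCCCCCCCCCCCCCCC(=O)OCCc1ccc(OC(C)=O)cc1 | intermediate
5 | 18-[2-(4-acetoxyphenyl)ethoxy]-18-oxooctadecanoic acid | OC(=O)CCCCCCCCCCCCCCCCC(=O)OCCc1ccc(OC(C)=O)cc1 | intermediate
6 | arachidic acid (eicosanoic acid) | CCCCCCCCCCCCCCCCCCCC(=O)O | starting material
7 | nonadecyl radical | [CH2]CCCCCCCCCCCCCCCCCC | intermediate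
8 | 17-[2-(4-acetoxyphenyl)ethoxy]-17-oxoheptadecyl radical | [CH2]CCCCCCCCCCCCCCCC(=O)OCCc1ccc(OC(C)=O)cc1 | intermediate
9 | 2-(4-acetoxyphenyl)ethyl hexatriacontanoate | CCCCCCCCCCCCCCCCCCCCCCCCCCCCCCCCCCCC(=O)OCCc1ccc(OC(C)=O)cc1 | intermediate
10 | 2-(4-hydroxyphenyl)ethyl hexatriacontanoate | CCCCCCCCCCCCCCCCCCCCCCCCCCCCCCCCCCCC(=O)OCCc1ccc(O)cc1 | target

Total step count: 5. Longest linear sequence: 5 steps (1 → 2 → 4 → 5 → 9 → 10); 3 and 6 are bought.

Steps most likely to fail

Step 4.
- What may go wrong: wax deposition that passivates the anode, competing oxidation of the aromatic ring, solvolytic loss of the acetyl group in the alkaline film at the cathode, and dilution of the cross-product by statistical homo-coupling.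
- Fallback: it makes the same C17–C18 bond without electrolysis, sets out from 5 and comes back at 9. Acid 5 is condensed with N-hydroxyphthalimide (N,N'-diisopropylcarbodiimide, cat. DMAP, CH2Cl2, rt) to the redox-active ester 1-(1,3-dioxoisoindolin-2-yl) 18-[2-(4-acetoxyphenyl)ethyl] octadecanedioate F1.
- Purchased 1-bromononadecane is turned with Mg in THF into nonadecylmagnesium bromide F2, and then with ZnCl2 (0.5 equiv) into dinonadecylzinc F3.
- A nickel-catalysed decarboxylative alkyl–alkyl coupling of the Negishi type between F1 and F3 (NiCl2(dme), 4,4'-di-tert-butyl-2,2'-bipyridine, THF–DMF, rt) should deliver 9. This reaction is known for primary redox-active esters with primary dialkylzincs and tolerates esters.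

Step 2.
- What may go wrong: DMAP-mediated acetyl transfer from the aryl acetate of one molecule to the primary alcohol of another, and rearrangement of the activated acid to an unreactive N-acylurea.
- Fallback: it reverses the order of acylations, sets out from 1 (with 3) and comes back at 4. Unprotected 1 and 3 are esterified with immobilised Candida antarctica lipase B (2-methyl-2-butanol, 4 Å molecular sieves, 50 °C). This enzyme acylates only the aliphatic hydroxyl group of phenolic alcohols and does not accept the bulky tert-butyl ester, so it should give 1-tert-butyl 18-[2-(4-hydroxyphenyl)ethyl] octadecanedioate F4.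
- Acetylation of the remaining phenol (Ac2O, pyridine, rt) then gives 4.

Step 5.
- What may go wrong: stalling because the waxy substrate crystallises out, or slow attack of the amine on the alkyl ester if the reaction has to be forced.
- Fallback: it gives up selective deacetylation, sets out from 9 and comes back at 10. Both ester groups of 9 are saponified (KOH, EtOH–toluene, reflux, then aq. HCl) and hexatriacontanoic acid F5 is collected by filtration.
- F5 is coupled with unprotected 1 under Mitsunobu conditions (PPh3, DIAD, THF, 45 °C). The far more acidic carboxylic acid protonates the betaine and supplies the nucleophile, and only the primary alcohol is activated, so the phenol stays free and 10 is formed directly.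

Further compounds
F1 | step 4 | 1-(1,3-dioxoisoindolin-2-yl) 18-[2-(4-acetoxyphenyl)ethyl] octadecanedioate | O=C1c2ccccc2C(=O)N1OC(=O)CCCCCCCCCCCCCCCCC(=O)OCCc1ccc(OC(C)=O)cc1
F2 | step 4 | nonadecylmagnesium bromide | CCCCCCCCCCCCCCCCCCC[Mg]Br
F3 | step 4 | dinonadecylzinc | CCCCCCCCCCCCCCCCCCC[Zn]CCCCCCCCCCCCCCCCCCC
F4 | step 2 | 1-tert-butyl 18-[2-(4-hydroxyphenyl)ethyl] octadecanedioate | CC(C)(C)OC(=O)CCCCCCCCCCCCCCCCC(=O)OCCc1ccc(O)cc1
F5 | step 5 | hexatriacontanoic acid | CCCCCCCCCCCCCCCCCCCCCCCCCCCCCCCCCCCC(=O)O
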